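Everything rests on opening the upper pyran at C4–C4a. Upper C4 is doubly benzylic: it bears ring D through lower C8, which sits between the oxygens on lower C7 and C8a, and its bond to C4a lies para to the C7 oxygen of ring A. A carbinol at C4 can therefore be ionised to a well-stabilised cation that the tethered ring A captures; this single operation closes the upper pyran, forms C4–C4a and sets C4 trans to C3. The precursor is an open-chain 2-benzyloxy-3-aryloxy-1,3-diarylpropan-1-ol whose two stereocentres (future upper C3 and C2) come from an epoxy alcohol and whose ring D, metalated between its oxygens, already carries the masked acetyl group.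

Key step: step 13

Abbreviations: Bn = benzyl; Ar = 3,4,5-tris(benzyloxy)phenyl; Fl = (2R,3S,4S)-3,7-bis(benzyloxy)-2-Ar-3,4-dihydro-2H-chromen-4-yl. Rings A, B and C belong to the upper flavan unit; ring D is the benzo ring of the lower unit.

Assumption: carbinol 16 is used as the mixture of its two C1 epimers, because both ionise to the same cation in step 13.

Step 1
Reactants: 1 3,4,5-tris(benzyloxy)benzaldehyde
Product: 2 ethyl (2E)-3-[3,4,5-tris(benzyloxy)phenyl]prop-2-enoate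
Conditions: Ph3P=CHCO2Et, toluene, 90 °C
Reagents that add atoms: ethyl (triphenylphosphoranylidene)acetate, CCOC(=O)C=P(c1ccccc1)(c1ccccc1)c1ccccc1
Why: Wittig olefination with a stabilised ylide, whose reversible addition to the aromatic aldehyde leads to the E-enoate.

Step 2
Reactants: 2 ethyl (2E)-3-[3,4,5-tris(benzyloxy)phenyl]prop-2-enoate
Product: 3 (2E)-3-[3,4,5-tris(benzyloxy)phenyl]prop-2-en-1-ol
Conditions: i-Bu2AlH, CH2Cl2, −78 → 0 °C
Reagents that add atoms: none
Why: 1,2-Reduction of the conjugated ester by i-Bu2AlH at low temperature should give the allylic alcohol and leave the alkene and the benzyl ethers alone.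

Step 3
Reactants: 3 (2E)-3-[3,4,5-tris(benzyloxy)phenyl]prop-2-en-1-ol
Product: 4 [(2S,3S)-3-[3,4,5-tris(benzyloxy)phenyl]oxiran-2-yl]methanol
Conditions: Ti(OiPr)4 (cat.), L-(+)-diethyl tartrate (cat.), t-BuOOH, 4 Å MS, CH2Cl2, −20 °C
Reagents that add atoms: tert-butyl hydroperoxide, CC(C)(C)OO
Why: Sharpless asymmetric epoxidation, in which the Ti(OiPr)4/L-(+)-tartrate complex binds the E-allylic alcohol and delivers oxygen to the face that gives the (2S,3S)-epoxide, which fixes future upper C3 directly and future upper C2 before its inversion.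

Step 4
Reactants: 4 [(2S,3S)-3-[3,4,5-tris(benzyloxy)phenyl]oxiran-2-yl]methanol; 5 3-(benzyloxy)phenol
Product: 6 (2S,3R)-3-[3-(benzyloxy)phenoxy]-3-[3,4,5-tris(benzyloxy)phenyl]propane-1,2-diol
Conditions: NaOH, H2O/1,4-dioxane, 70 °C
Reagents that add atoms: none
Why: SN2 opening of a 3-aryl-2,3-epoxy alcohol by phenoxide in aqueous base is known to occur at the benzylic C3, which is inverted to R while C2 keeps its configuration, so the erythro arrangement that maps onto 2,3-trans in the flavan results.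

Step 5
Reactants: 6 (2S,3R)-3-[3-(benzyloxy)phenoxy]-3-[3,4,5-tris(benzyloxy)phenyl]propane-1,2-diol
Product: 7 (4S)-4-{(R)-[3-(benzyloxy)phenoxy][3,4,5-tris(benzyloxy)phenyl]methyl}-2-phenyl-1,3-dioxolane (both epimers at the acetal carbon)
Conditions: PhCH(OMe)2, camphorsulfonic acid (cat.), CH2Cl2, rt
Reagents that add atoms: benzaldehyde dimethyl acetal, COC(OC)c1ccccc1
Why: Acid-catalysed transacetalisation closes the five-membered benzylidene acetal on the 1,2-diol, and the new acetal carbon may form as both epimers because it becomes a benzylic CH2 in step 6.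

Step 6
Reactants: 7 (4S)-4-{(R)-[3-(benzyloxy)phenoxy][3,4,5-tris(benzyloxy)phenyl]methyl}-2-phenyl-1,3-dioxolane
Product: 8 (2S,3R)-2-(benzyloxy)-3-[3-(benzyloxy)phenoxy]-3-[3,4,5-tris(benzyloxy)phenyl]propan-1-ol
Conditions: i-Bu2AlH, CH2Cl2, −78 → 0 °C
Reagents that add atoms: none
Why: Regioselective reductive opening of a benzylidene acetal, in which the aluminium hydride binds the less hindered primary oxygen, that C–O bond breaks and hydride reduces the resulting oxocarbenium, so the benzyl group stays on the secondary oxygen.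

Step 7
Reactants: 8 (2S,3R)-2-(benzyloxy)-3-[3-(benzyloxy)phenoxy]-3-[3,4,5-tris(benzyloxy)phenyl]propan-1-ol
Product: 9 (2R,3R)-2-(benzyloxy)-3-[3-(benzyloxy)phenoxy]-3-[3,4,5-tris(benzyloxy)phenyl]propanal
Conditions: Dess–Martin periodinane, CH2Cl2, 0 °C → rt
Reagents that add atoms: none
Why: Dess–Martin oxidation is non-basic and stops at the aldehyde, so the α-benzyloxy centre should not epimerise and the β-aryloxy group should not be eliminated (the descriptor at C2 changes only through the priority rules).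

Step 8
Reactants: 10 1-(2,4-dihydroxyphenyl)ethanone
Product: 11 1-(2,4-dihydroxy-3-iodophenyl)ethanone
Conditions: I2, HIO3, EtOH/H2O, rt
Reagents that add atoms: iodine, II; iodic acid, OI(=O)=O
Why: Electrophilic aromatic iodination at C3, the position ortho to both hydroxyls, with HIO3 returning the iodide formed to iodine.

Step 9
Reactants: 11 1-(2,4-dihydroxy-3-iodophenyl)ethanone
Product: 12 1-[4-(benzyloxy)-2-hydroxy-3-iodophenyl]ethanone
Conditions: BnBr (1 equiv), K2CO3, acetone, reflux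
Reagents that add atoms: benzyl bromide, BrCc1ccccc1
Why: Williamson etherification that is selective for the 4-hydroxyl, because the 2-hydroxyl is held in a hydrogen bond to the carbonyl and is less acidic.

Step 10
Reactants: 12 1-[4-(benzyloxy)-2-hydroxy-3-iodophenyl]ethanone
Product: 13 1-[4-(benzyloxy)-3-iodo-2-(prop-2-en-1-yloxy)phenyl]ethanone
Conditions: allyl bromide, K2CO3, DMF, 60 °C
Reagents that add atoms: allyl bromide, C=CCBr
Why: Williamson etherification of the remaining chelated phenol under more forcing conditions installs an allyl group, which is orthogonal to benzyl and can later be removed by zerovalent palladium.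

Step 11
Reactants: 13 1-[4-(benzyloxy)-3-iodo-2-(prop-2-en-1-yloxy)phenyl]ethanone
Product: 14 2-[4-(benzyloxy)-3-iodo-2-(prop-2-en-1-yloxy)phenyl]-2-methyl-1,3-dioxolane
Conditions: Me3SiOCH2CH2OSiMe3, Me3SiOTf (cat.), CH2Cl2, −78 → −20 °C
Reagents that add atoms: 1,2-bis(trimethylsilyloxy)ethane, C[Si](C)(C)OCCO[Si](C)(C)C
Why: Silyl triflate-catalysed ketalisation with the bis-silyl ether of ethylene glycol masks the enolisable acetyl group at low temperature and avoids hot protic acid, which could deiodinate the electron-rich ring.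

Step 12
Reactants: 14 2-[4-(benzyloxy)-3-iodo-2-(prop-2-en-1-yloxy)phenyl]-2-methyl-1,3-dioxolane; 9 (2R,3R)-2-(benzyloxy)-3-[3-(benzyloxy)phenoxy]-3-[3,4,5-tris(benzyloxy)phenyl]propanal
Product: 16 (2S,3R)-2-(benzyloxy)-1-[6-(benzyloxy)-3-(2-methyl-1,3-dioxolan-2-yl)-2-(prop-2-en-1-yloxy)phenyl]-3-[3-(benzyloxy)phenoxy]-3-[3,4,5-tris(benzyloxy)phenyl]propan-1-ol (both C1 epimers), via aryllithium 15 (not isolated)
Conditions: n-BuLi, THF, −78 °C; then 9, −78 → −40 °C; H2O quench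
Reagents that add atoms: none
Why: Iodine–lithium exchange is much faster at −78 °C than attack on the allyl or benzyl ethers and places the metal between the two ring D oxygens, and 1,2-addition of the aryllithium to the aldehyde then gives the carbinol, whose new centre is left uncontrolled because step 13 removes it.

Step 13
Reactants: 16 (2S,3R)-2-(benzyloxy)-1-[6-(benzyloxy)-3-(2-methyl-1,3-dioxolan-2-yl)-2-(prop-2-en-1-yloxy)phenyl]-3-[3-(benzyloxy)phenoxy]-3-[3,4,5-tris(benzyloxy)phenyl]propan-1-ol (both C1 epimers)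
Product: 17 (2R,3S,4S)-3,7-bis(benzyloxy)-4-[6-(benzyloxy)-3-(2-methyl-1,3-dioxolan-2-yl)-2-(prop-2-en-1-yloxy)phenyl]-2-[3,4,5-tris(benzyloxy)phenyl]-3,4-dihydro-2H-chromene
Conditions: BF3·OEt2 (0.5 equiv), 4 Å MS, CH2Cl2 (0.01 M), −78 → −20 °C; Et3N quench
Reagents that add atoms: none
Why: BF3·OEt2 ionises the C1 carbinol of either epimer to a benzylic cation that is delocalised onto the two ortho oxygens of ring D; the tethered 3-benzyloxyphenyl ether attacks it through the carbon para to its benzyloxy group and loss of a proton restores ring A, which forms upper C4–C4a (intramolecular Friedel–Crafts alkylation of SN1 type). The closest known reaction type is the acid-mediated cyclisation of aryl ethers onto benzylic cations to give 4-arylchromans. The upper pyran closes as a six-membered ring in which the attacked arene bond C4a–C8a becomes part of the ring (6-endo with respect to ring A, exo with respect to the leaving hydroxyl). The new centre C4 is controlled by the resident C2 and C3 centres through a chair-like transition state in which the C2 aryl group, the C3 benzyloxy group and the ring D aryl group are all pseudo-equatorial, which gives 3,4-trans and hence 4S. The step needs this diastereoselectivity and also site selectivity, namely closure onto ring A para to its benzyloxy group and not between its two oxygens or onto ring B; the first is favoured sterically and the second by the preference for six-membered over five-membered (indane) closure, while high dilution suppresses intermolecular alkylation and the sieves protect the dioxolane from the water released.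

Step 14
Reactants: 17 (2R,3S,4S)-3,7-bis(benzyloxy)-4-[6-(benzyloxy)-3-(2-methyl-1,3-dioxolan-2-yl)-2-(prop-2-en-1-yloxy)phenyl]-2-[3,4,5-tris(benzyloxy)phenyl]-3,4-dihydro-2H-chromene
Product: 18 1-[4-(benzyloxy)-3-Fl-2-(prop-2-en-1-yloxy)phenyl]ethanone
Conditions: 1 M HCl, THF, rt
Reagents that add atoms: water, O
Why: Acid hydrolysis of the dioxolane runs through an oxocarbenium stabilised by the para benzyloxy group and is mild enough to leave the allyl and benzyl ethers and the 5-deoxy interflavanyl bond intact.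

Step 15
Reactants: 18 1-[4-(benzyloxy)-3-Fl-2-(prop-2-en-1-yloxy)phenyl]ethanone; 1 3,4,5-tris(benzyloxy)benzaldehyde
Product: 19 (2E)-1-[4-(benzyloxy)-3-Fl-2-(prop-2-en-1-yloxy)phenyl]-3-[3,4,5-tris(benzyloxy)phenyl]prop-2-en-1-one
Conditions: KOH, EtOH/THF, rt
Reagents that add atoms: none
Why: Claisen–Schmidt condensation of the methyl ketone enolate with the non-enolisable aldehyde followed by E1cB dehydration gives the E-enone, and without a free 2'-hydroxyl no flavanone can form.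

Step 16
Reactants: 19 (2E)-1-[4-(benzyloxy)-3-Fl-2-(prop-2-en-1-yloxy)phenyl]-3-[3,4,5-tris(benzyloxy)phenyl]prop-2-en-1-one
Product: 20 [4-(benzyloxy)-3-Fl-2-(prop-2-en-1-yloxy)phenyl]{(2R,3S)-3-[3,4,5-tris(benzyloxy)phenyl]oxiran-2-yl}methanone
Conditions: poly-L-leucine, urea–H2O2, DBU, THF, rt
Reagents that add atoms: urea–hydrogen peroxide, NC(N)=O.OO
Why: Juliá–Colonna epoxidation, in which hydroperoxide adds to the enone held at the N-terminus of the poly-L-leucine helix and for E-chalcones gives the (2R,3S)-epoxide under catalyst control, the isolated allyl alkene being inert to the nucleophilic oxidant.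

Step 17
Reactants: 20 [4-(benzyloxy)-3-Fl-2-(prop-2-en-1-yloxy)phenyl]{(2R,3S)-3-[3,4,5-tris(benzyloxy)phenyl]oxiran-2-yl}methanone
Product: 22 (2R,3R)-7-(benzyloxy)-3-hydroxy-8-Fl-2-[3,4,5-tris(benzyloxy)phenyl]-2,3-dihydro-4H-chromen-4-one, via free phenol epoxy ketone 21 (not isolated)
Conditions: Pd(PPh3)4 (cat.), K2CO3, MeOH/THF, rt
Reagents that add atoms: none
Why: Zerovalent palladium ionises the allyl aryl ether (Tsuji–Trost deallylation, π-allyl trapped by methanol) and the phenoxide then opens the epoxide at the benzylic carbon by 6-endo SN2 attack with inversion, a known cyclisation of 2'-hydroxychalcone epoxides, which sets lower C2 as R trans to the retained 3R hydroxyl.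

Step 18
Reactants: 22 (2R,3R)-7-(benzyloxy)-3-hydroxy-8-Fl-2-[3,4,5-tris(benzyloxy)phenyl]-2,3-dihydro-4H-chromen-4-one
Product: 23 (2R,3R)-8-[(2R,3S,4S)-3,7-dihydroxy-2-(3,4,5-trihydroxyphenyl)-3,4-dihydro-2H-chromen-4-yl]-3,7-dihydroxy-2-(3,4,5-trihydroxyphenyl)-2,3-dihydro-4H-chromen-4-one (target)
Conditions: H2 (1 atm), Pd(OH)2/C, THF/MeOH, rt
Reagents that add atoms: none
Why: Hydrogenolysis over Pd(OH)2/C cleaves the nine benzyl ethers, while the aryl ketone, the cyclic benzylic C–O bonds and the interflavanyl C–C bond should be stable at 1 atm and room temperature.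

Compound list

1 | 3,4,5-tris(benzyloxy)benzaldehyde | O=Cc1cc(OCc2ccccc2)c(OCc2ccccc2)c(OCc2ccccc2)c1 | starting material
2 | ethyl (2E)-3-[3,4,5-tris(benzyloxy)phenyl]prop-2-enoate | CCOC(=O)/C=C/c1cc(OCc2ccccc2)c(OCc2ccccc2)c(OCc2ccccc2)c1 | intermediate
3 | (2E)-3-[3,4,5-tris(benzyloxy)phenyl]prop-2-en-1-ol | OC/C=C/c1cc(OCc2ccccc2)c(OCc2ccccc2)c(OCc2ccccc2)c1 | intermediate
4 | [(2S,3S)-3-[3,4,5-tris(benzyloxy)phenyl]oxiran-2-yl]methanol | OC[C@@H]1O[C@H]1c1cc(OCc2ccccc2)c(OCc2ccccc2)c(OCc2ccccc2)c1 | intermediate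
5 | 3-(benzyloxy)phenol | Oc1cccc(OCc2ccccc2)c1 | starting material
6 | (2S,3R)-3-[3-(benzyloxy)phenoxy]-3-[3,4,5-tris(benzyloxy)phenyl]propane-1,2-diol | OC[C@H](O)[C@@H](c1cc(OCc2ccccc2)c(OCc2ccccc2)c(OCc2ccccc2)c1)Oc1cccc(OCc2ccccc2)c1 | intermediate
7 | (4S)-4-{(R)-[3-(benzyloxy)phenoxy][3,4,5-tris(benzyloxy)phenyl]methyl}-2-phenyl-1,3-dioxolane, both epimers at the acetal carbon | c1ccccc1C1OC[C@H](O1)[C@@H](c1cc(OCc2ccccc2)c(OCc2ccccc2)c(OCc2ccccc2)c1)Oc1cccc(OCc2ccccc2)c1 | intermediate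
8 | (2S,3R)-2-(benzyloxy)-3-[3-(benzyloxy)phenoxy]-3-[3,4,5-tris(benzyloxy)phenyl]propan-1-ol | OC[C@H](OCc1ccccc1)[C@@H](c1cc(OCc2ccccc2)c(OCc2ccccc2)c(OCc2ccccc2)c1)Oc1cccc(OCc2ccccc2)c1 | intermediate
9 | (2R,3R)-2-(benzyloxy)-3-[3-(benzyloxy)phenoxy]-3-[3,4,5-tris(benzyloxy)phenyl]propanal | O=C[C@H](OCc1ccccc1)[C@@H](c1cc(OCc2ccccc2)c(OCc2ccccc2)c(OCc2ccccc2)c1)Oc1cccc(OCc2ccccc2)c1 | intermediate
10 | 1-(2,4-dihydroxyphenyl)ethanone (2,4-dihydroxyacetophenone) | CC(=O)c1ccc(O)cc1O | starting material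
11 | 1-(2,4-dihydroxy-3-iodophenyl)ethanone | CC(=O)c1ccc(O)c(I)c1O | intermediate
12 | 1-[4-(benzyloxy)-2-hydroxy-3-iodophenyl]ethanone | CC(=O)c1ccc(OCc2ccccc2)c(I)c1O | intermediate
13 | 1-[4-(benzyloxy)-3-iodo-2-(prop-2-en-1-yloxy)phenyl]ethanone | CC(=O)c1ccc(OCc2ccccc2)c(I)c1OCC=C | intermediate
14 | 2-[4-(benzyloxy)-3-iodo-2-(prop-2-en-1-yloxy)phenyl]-2-methyl-1,3-dioxolane | CC1(OCCO1)c1ccc(OCc2ccccc2)c(I)c1OCC=C | intermediate
15 | [6-(benzyloxy)-3-(2-methyl-1,3-dioxolan-2-yl)-2-(prop-2-en-1-yloxy)phenyl]lithium | CC1(OCCO1)c1ccc(OCc2ccccc2)c([Li])c1OCC=C | intermediate (not isolated)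
16 | (2S,3R)-2-(benzyloxy)-1-[6-(benzyloxy)-3-(2-methyl-1,3-dioxolan-2-yl)-2-(prop-2-en-1-yloxy)phenyl]-3-[3-(benzyloxy)phenoxy]-3-[3,4,5-tris(benzyloxy)phenyl]propan-1-ol, both C1 epimers | CC1(OCCO1)c1ccc(OCc2ccccc2)c(C(O)[C@H](OCc2ccccc2)[C@@H](c2cc(OCc3ccccc3)c(OCc3ccccc3)c(OCc3ccccc3)c2)Oc2cccc(OCc3ccccc3)c2)c1OCC=C | intermediate
17 | (2R,3S,4S)-3,7-bis(benzyloxy)-4-[6-(benzyloxy)-3-(2-methyl-1,3-dioxolan-2-yl)-2-(prop-2-en-1-yloxy)phenyl]-2-[3,4,5-tris(benzyloxy)phenyl]-3,4-dihydro-2H-chromene | CC1(OCCO1)c1ccc(OCc2ccccc2)c([C@@H]2c3ccc(OCc4ccccc4)cc3O[C@H](c3cc(OCc4ccccc4)c(OCc4ccccc4)c(OCc4ccccc4)c3)[C@H]2OCc2ccccc2)c1OCC=C | intermediate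
18 | 1-{4-(benzyloxy)-3-[(2R,3S,4S)-3,7-bis(benzyloxy)-2-[3,4,5-tris(benzyloxy)phenyl]-3,4-dihydro-2H-chromen-4-yl]-2-(prop-2-en-1-yloxy)phenyl}ethanone | CC(=O)c1ccc(OCc2ccccc2)c([C@@H]2c3ccc(OCc4ccccc4)cc3O[C@H](c3cc(OCc4ccccc4)c(OCc4ccccc4)c(OCc4ccccc4)c3)[C@H]2OCc2ccccc2)c1OCC=C | intermediate
19 | (2E)-1-{4-(benzyloxy)-3-[(2R,3S,4S)-3,7-bis(benzyloxy)-2-[3,4,5-tris(benzyloxy)phenyl]-3,4-dihydro-2H-chromen-4-yl]-2-(prop-2-en-1-yloxy)phenyl}-3-[3,4,5-tris(benzyloxy)phenyl]prop-2-en-1-one | O=C(/C=C/c1cc(OCc2ccccc2)c(OCc2ccccc2)c(OCc2ccccc2)c1)c1ccc(OCc2ccccc2)c([C@@H]2c3ccc(OCc4ccccc4)cc3O[C@H](c3cc(OCc4ccccc4)c(OCc4ccccc4)c(OCc4ccccc4)c3)[C@H]2OCc2ccccc2)c1OCC=C | intermediate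
20 | {4-(benzyloxy)-3-[(2R,3S,4S)-3,7-bis(benzyloxy)-2-[3,4,5-tris(benzyloxy)phenyl]-3,4-dihydro-2H-chromen-4-yl]-2-(prop-2-en-1-yloxy)phenyl}{(2R,3S)-3-[3,4,5-tris(benzyloxy)phenyl]oxiran-2-yl}methanone | O=C([C@@H]1O[C@H]1c1cc(OCc2ccccc2)c(OCc2ccccc2)c(OCc2ccccc2)c1)c1ccc(OCc2ccccc2)c([C@@H]2c3ccc(OCc4ccccc4)cc3O[C@H](c3cc(OCc4ccccc4)c(OCc4ccccc4)c(OCc4ccccc4)c3)[C@H]2OCc2ccccc2)c1OCC=C | intermediate
21 | {4-(benzyloxy)-3-[(2R,3S,4S)-3,7-bis(benzyloxy)-2-[3,4,5-tris(benzyloxy)phenyl]-3,4-dihydro-2H-chromen-4-yl]-2-hydroxyphenyl}{(2R,3S)-3-[3,4,5-tris(benzyloxy)phenyl]oxiran-2-yl}methanone | O=C([C@@H]1O[C@H]1c1cc(OCc2ccccc2)c(OCc2ccccc2)c(OCc2ccccc2)c1)c1ccc(OCc2ccccc2)c([C@@H]2c3ccc(OCc4ccccc4)cc3O[C@H](c3cc(OCc4ccccc4)c(OCc4ccccc4)c(OCc4ccccc4)c3)[C@H]2OCc2ccccc2)c1O | intermediate (not isolated)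
22 | (2R,3R)-7-(benzyloxy)-8-[(2R,3S,4S)-3,7-bis(benzyloxy)-2-[3,4,5-tris(benzyloxy)phenyl]-3,4-dihydro-2H-chromen-4-yl]-3-hydroxy-2-[3,4,5-tris(benzyloxy)phenyl]-2,3-dihydro-4H-chromen-4-one | O=C1c2ccc(OCc3ccccc3)c([C@@H]3c4ccc(OCc5ccccc5)cc4O[C@H](c4cc(OCc5ccccc5)c(OCc5ccccc5)c(OCc5ccccc5)c4)[C@H]3OCc3ccccc3)c2O[C@H](c2cc(OCc3ccccc3)c(OCc3ccccc3)c(OCc3ccccc3)c2)[C@H]1O | intermediate
23 | (2R,3R)-8-[(2R,3S,4S)-3,7-dihydroxy-2-(3,4,5-trihydroxyphenyl)-3,4-dihydro-2H-chromen-4-yl]-3,7-dihydroxy-2-(3,4,5-trihydroxyphenyl)-2,3-dihydro-4H-chromen-4-one | O=C1c2ccc(O)c([C@@H]3c4ccc(O)cc4O[C@H](c4cc(O)c(O)c(O)c4)[C@H]3O)c2O[C@H](c2cc(O)c(O)c(O)c2)[C@H]1O | target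

Total step count: 18.
Longest linear sequence: 14 steps (steps 1–7 and 12–18, from aldehyde 1); the ring D fragment takes 4 steps (8–11) and joins at step 12.

Steps most likely to fail

Step 13. The cation may be diverted before ring A captures it (hydride shift from the neighbouring benzyloxy carbon, five-membered closure onto ring B, loss of a ring D ether group under the Lewis acid), or C4 may close with poor trans selectivity. The fallback sets out from carbinol 16 and avoids a free cation and a Lewis acid. Removal of the allyl group with Pd(PPh3)4 and morpholine in THF should give the phenolic carbinol F1. On gentle heating in toluene this o-hydroxybenzyl alcohol should lose water to a neutral ortho-quinone methide, to which ring A adds in conjugate fashion through the same carbon, giving the phenolic 4-arylflavan F2. Allylation of F2 (allyl bromide, K2CO3, DMF) comes back to the route at 17.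

Step 16. The aroyl ring is flanked by the allyloxy group and the bulky flavanyl substituent, so the enone may bind poorly to the polypeptide, with slow turnover and weak facial selectivity. The fallback sets out from chalcone 19 and gives up catalyst control. Weitz–Scheffer epoxidation (H2O2, NaOH, MeOH/THF) should give both trans-epoxides. Because the upper unit is a single enantiomer these are diastereomers, epoxide 20 and the (2S,3R)-epoxide diastereomer F3, which would be separated by chromatography. The route is rejoined at 20.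

Step 17. After deallylation the phenoxide may close in the five-membered mode at the carbon next to the carbonyl, or the base may degrade the epoxy ketone or the hydroxy ketone formed. The fallback sets out from chalcone 19 and replaces the base-mediated closure by an acid-mediated one. Deallylation (Pd(PPh3)4, morpholine, THF) should give the 2'-hydroxychalcone F4, and protection (MOMCl, i-Pr2NEt, CH2Cl2) the methoxymethyl ether F5. Juliá–Colonna epoxidation as in step 16 should then give the (2R,3S)-epoxide F6. HCl in MeOH/THF at 50 °C removes the acetal and lets the phenol open the protonated epoxide at the benzylic carbon with inversion, which comes back to the route at 22.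

Further compounds

F1 | step 13 | (2S,3R)-2-(benzyloxy)-1-[6-(benzyloxy)-2-hydroxy-3-(2-methyl-1,3-dioxolan-2-yl)phenyl]-3-[3-(benzyloxy)phenoxy]-3-[3,4,5-tris(benzyloxy)phenyl]propan-1-ol, both C1 epimers | CC1(OCCO1)c1ccc(OCc2ccccc2)c(C(O)[C@H](OCc2ccccc2)[C@@H](c2cc(OCc3ccccc3)c(OCc3ccccc3)c(OCc3ccccc3)c2)Oc2cccc(OCc3ccccc3)c2)c1O
F2 | step 13 | 3-(benzyloxy)-2-[(2R,3S,4S)-3,7-bis(benzyloxy)-2-[3,4,5-tris(benzyloxy)phenyl]-3,4-dihydro-2H-chromen-4-yl]-6-(2-methyl-1,3-dioxolan-2-yl)phenol | CC1(OCCO1)c1ccc(OCc2ccccc2)c([C@@H]2c3ccc(OCc4ccccc4)cc3O[C@H](c3cc(OCc4ccccc4)c(OCc4ccccc4)c(OCc4ccccc4)c3)[C@H]2OCc2ccccc2)c1O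
F3 | step 16 | {4-(benzyloxy)-3-[(2R,3S,4S)-3,7-bis(benzyloxy)-2-[3,4,5-tris(benzyloxy)phenyl]-3,4-dihydro-2H-chromen-4-yl]-2-(prop-2-en-1-yloxy)phenyl}{(2S,3R)-3-[3,4,5-tris(benzyloxy)phenyl]oxiran-2-yl}methanone | O=C([C@H]1O[C@@H]1c1cc(OCc2ccccc2)c(OCc2ccccc2)c(OCc2ccccc2)c1)c1ccc(OCc2ccccc2)c([C@@H]2c3ccc(OCc4ccccc4)cc3O[C@H](c3cc(OCc4ccccc4)c(OCc4ccccc4)c(OCc4ccccc4)c3)[C@H]2OCc2ccccc2)c1OCC=C
F4 | step 17 | (2E)-1-{4-(benzyloxy)-3-[(2R,3S,4S)-3,7-bis(benzyloxy)-2-[3,4,5-tris(benzyloxy)phenyl]-3,4-dihydro-2H-chromen-4-yl]-2-hydroxyphenyl}-3-[3,4,5-tris(benzyloxy)phenyl]prop-2-en-1-one | O=C(/C=C/c1cc(OCc2ccccc2)c(OCc2ccccc2)c(OCc2ccccc2)c1)c1ccc(OCc2ccccc2)c([C@@H]2c3ccc(OCc4ccccc4)cc3O[C@H](c3cc(OCc4ccccc4)c(OCc4ccccc4)c(OCc4ccccc4)c3)[C@H]2OCc2ccccc2)c1O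
F5 | step 17 | (2E)-1-{4-(benzyloxy)-3-[(2R,3S,4S)-3,7-bis(benzyloxy)-2-[3,4,5-tris(benzyloxy)phenyl]-3,4-dihydro-2H-chromen-4-yl]-2-(methoxymethoxy)phenyl}-3-[3,4,5-tris(benzyloxy)phenyl]prop-2-en-1-one | O=C(/C=C/c1cc(OCc2ccccc2)c(OCc2ccccc2)c(OCc2ccccc2)c1)c1ccc(OCc2ccccc2)c([C@@H]2c3ccc(OCc4ccccc4)cc3O[C@H](c3cc(OCc4ccccc4)c(OCc4ccccc4)c(OCc4ccccc4)c3)[C@H]2OCc2ccccc2)c1OCOC
F6 | step 17 | {4-(benzyloxy)-3-[(2R,3S,4S)-3,7-bis(benzyloxy)-2-[3,4,5-tris(benzyloxy)phenyl]-3,4-dihydro-2H-chromen-4-yl]-2-(methoxymethoxy)phenyl}{(2R,3S)-3-[3,4,5-tris(benzyloxy)phenyl]oxiran-2-yl}methanone | O=C([C@@H]1O[C@H]1c1cc(OCc2ccccc2)c(OCc2ccccc2)c(OCc2ccccc2)c1)c1ccc(OCc2ccccc2)c([C@@H]2c3ccc(OCc4ccccc4)cc3O[C@H](c3cc(OCc4ccccc4)c(OCc4ccccc4)c(OCc4ccccc4)c3)[C@H]2OCc2ccccc2)c1OCOC
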